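**Overview**

1. The retrosynthesis cuts three C–C bonds (lignan numbering): C7'–C2 (ring B, Friedel–Crafts alkylation), C7'–C1' (guaiacyl ring to a carbonyl carbon) and C1–C7 (ring A to an acyl carbon).
2. The third cut is possible because the chain C7–C8(Me)–C8'(Me)–C7' with its cis methyls is a meso-2,3-dimethylsuccinyl unit, and ring A is a syringyl ring whose C2 and C6 are equivalent, so it can be attached through C1 first and closed at either ortho carbon later.
3. Forward: ring A is joined to C7 as meso-2,3-dimethylsuccinic anhydride is opened by an arylzinc under chiral rhodium catalysis. The ketone is reduced to CH2, the acid end becomes a Weinreb amide that takes the guaiacyl ring at C7', and ring B closes last (C7'–C2).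
4. Stereochemistry: the cis C8/C8' methyls come from syn hydrogenation of 2,3-dimethylmaleic anhydride; their absolute sense (8R,8'R) comes from the catalyst's choice between the enantiotopic carbonyls; C7' (R) comes from substrate control in the cation cyclization (aryl trans to the C8' methyl).
5. Both phenols are carried as triisopropylsilyl ethers, which tolerate the aryllithium, TFA and BF3 stages, and are released together at the end.

Key step: step 3

Assumption: the sense of induction of the rhodium–phosphinooxazoline catalyst with this arylzinc is not taken from analogy; the ligand enantiomer used is the one that a pilot run (chiral HPLC, later the sign of rotation of the target) shows to give the (2R,3S) keto acid.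

**Route**

Step 1
Reactants: 1 2,3-dimethylmaleic anhydride
Product: 2 meso-2,3-dimethylsuccinic anhydride ((3R,4S)-3,4-dimethyloxolane-2,5-dione, methyls cis)
Conditions: H2 (4 atm), 10% Pd/C, dry EtOAc, rt
Reagents that add atoms: none
Why: Heterogeneous catalytic hydrogenation delivers both hydrogens to the same face of the ring alkene, so the two methyls end cis and the product is the meso anhydride; the neutral, aprotic medium leaves the anhydride and its epimerizable α-carbons untouched.

Step 2
Reactants: 3 4-bromo-2,6-dimethoxyphenol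
Product: 4 (4-bromo-2,6-dimethoxyphenoxy)triisopropylsilane
Conditions: TIPSCl, imidazole, DMF, rt to 40 °C
Reagents that add atoms: triisopropylsilyl chloride (TIPSCl), CC(C)[Si](Cl)(C(C)C)C(C)C
Why: Silyl ether formation on a phenol with imidazole as base and nucleophilic catalyst; the triisopropylsilyl ether is preferred to a benzyl ether because it should survive the later TFA and hydrogenation-type conditions that an aryl benzyl ether flanked by two methoxy groups may not.

Step 3
Reactants: 4 (4-bromo-2,6-dimethoxyphenoxy)triisopropylsilane; 2 meso-2,3-dimethylsuccinic anhydride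
Product: 7 (2R,3S)-4-[3,5-dimethoxy-4-(triisopropylsilyloxy)phenyl]-2,3-dimethyl-4-oxobutanoic acid, via aryllithium 5 (not isolated), via arylzinc triflate 6 (not isolated)
Conditions: n-BuLi, THF, −78 °C; Zn(OTf)2, −78 °C to rt; then added to 2, [Rh(cod)Cl]2 (5 mol %), t-Bu-PHOX (10 mol %, enantiomer per the assumption), DMF, 50 °C; cold 1 M HCl work-up
Reagents that add atoms: none
Why: The ligated monovalent rhodium inserts into one of the two enantiotopic acyl–oxygen bonds of the flat, rigid meso anhydride to give an acyl rhodium carboxylate (trivalent rhodium), the aryl group passes from zinc to rhodium, and reductive elimination forms the C1–C7 aryl–acyl bond and returns monovalent rhodium. The closest known reaction type is the rhodium–phosphinooxazoline-catalysed enantioselective acyl cross-coupling of cyclic meso succinic anhydrides, cis-2,3-dimethylsuccinic anhydride among them, with arylzinc reagents made in the flask from an aryllithium and Zn(OTf)2. No ring is closed in this step; the five-membered anhydride ring is opened, so no mode of closure applies. No new stereogenic carbon is created either: the two centres already present and mirror-related in 2 receive their absolute sense from the chiral ligand, which sends rhodium to the carbonyl on the (S)-configured ring carbon, so that this carbon becomes C3 (S, α to the ketone) and the other becomes C2 (R, α to the acid). The step needs enantiotopic-group selection and transfer of exactly one aryl group; the first rests on the ligand, the second on the substrate, because the zinc carboxylate formed at the far end is inert and an arylzinc does not add to the new ketone. Aryl bromide 4 suits the coupling because both positions ortho to zinc carry hydrogen and the silyl ether is remote, and the cold, weakly acidic work-up protects C3, which is now α to an aryl ketone.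

Step 4
Reactants: 7 (2R,3S)-4-[3,5-dimethoxy-4-(triisopropylsilyloxy)phenyl]-2,3-dimethyl-4-oxobutanoic acid
Product: 8 (2R,3R)-4-[3,5-dimethoxy-4-(triisopropylsilyloxy)phenyl]-2,3-dimethylbutanoic acid
Conditions: Et3SiH (4 equiv), TFA/CH2Cl2, 0 °C to rt
Reagents that add atoms: none
Why: Ionic hydrogenation (Kursanov–Parnes reduction): the protonated aryl ketone, and then the benzylic carbinol or any γ-lactone formed from it, is ionized to a benzylic cation stabilized by the trioxygenated ring and captured by hydride from Et3SiH; no stereocentre is made, the C3 label changes from S to R only because the neighbouring carbon loses CIP rank, and the aryl silyl ether should be stable to TFA.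

Step 5
Reactants: 8 (2R,3R)-4-[3,5-dimethoxy-4-(triisopropylsilyloxy)phenyl]-2,3-dimethylbutanoic acid
Product: 10 (2R,3R)-4-[3,5-dimethoxy-4-(triisopropylsilyloxy)phenyl]-N-methoxy-N,2,3-trimethylbutanamide, via acyl imidazolide 9 (not isolated)
Conditions: CDI, CH2Cl2, rt; then MeNH(OMe)·HCl, rt
Reagents that add atoms: N,O-dimethylhydroxylamine hydrochloride, CNOC.Cl
Why: Amide formation through the acyl imidazolide (carbonyldiimidazole activation), a near-neutral method in which the amine hydrochloride itself protonates the departing imidazole, so the α-stereocentre C2 is never exposed to base.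

Step 6
Reactants: 11 4-bromo-2-methoxyphenol
Product: 12 (4-bromo-2-methoxyphenoxy)triisopropylsilane
Conditions: TIPSCl, imidazole, DMF, rt
Reagents that add atoms: triisopropylsilyl chloride (TIPSCl), CC(C)[Si](Cl)(C(C)C)C(C)C
Why: Silyl ether formation on a phenol, giving the pendant aryl fragment with the same protecting group as ring A so that both can be removed in one final operation.

Step 7
Reactants: 12 (4-bromo-2-methoxyphenoxy)triisopropylsilane; 10 (2R,3R)-4-[3,5-dimethoxy-4-(triisopropylsilyloxy)phenyl]-N-methoxy-N,2,3-trimethylbutanamide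
Product: 14 (2R,3R)-4-[3,5-dimethoxy-4-(triisopropylsilyloxy)phenyl]-1-[3-methoxy-4-(triisopropylsilyloxy)phenyl]-2,3-dimethylbutan-1-one, via arylmagnesium bromide 13 (not isolated)
Conditions: Mg turnings (iodine crystal), THF, 40 °C; then 10, THF, 0 °C to rt; cold 1 M HCl quench
Reagents that add atoms: none
Why: Weinreb ketone synthesis: the aryl Grignard reagent adds once to the N-methoxy-N-methyl amide to give a chelated tetrahedral magnesium adduct that collapses to the ketone only on the cold acidic quench, which prevents over-addition and keeps the α-stereocentre (C8') away from base.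

Step 8
Reactants: 14 (2R,3R)-4-[3,5-dimethoxy-4-(triisopropylsilyloxy)phenyl]-1-[3-methoxy-4-(triisopropylsilyloxy)phenyl]-2,3-dimethylbutan-1-one
Product: 15 (1RS,2R,3R)-4-[3,5-dimethoxy-4-(triisopropylsilyloxy)phenyl]-1-[3-methoxy-4-(triisopropylsilyloxy)phenyl]-2,3-dimethylbutan-1-ol (both C1 epimers, used together)
Conditions: NaBH4, MeOH/THF, 0 °C
Reagents that add atoms: none
Why: Borohydride reduction of the aryl ketone at low temperature; the configuration of the new carbinol carbon need not be controlled because both epimers give the same planar benzylic cation in the next step.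

Step 9
Reactants: 15 (1RS,2R,3R)-4-[3,5-dimethoxy-4-(triisopropylsilyloxy)phenyl]-1-[3-methoxy-4-(triisopropylsilyloxy)phenyl]-2,3-dimethylbutan-1-ol
Product: 16 (7'R,8R,8'R)-3,3',5-trimethoxy-4,4'-bis(triisopropylsilyloxy)-2,7'-cyclolignan
Conditions: BF3·OEt2 (20 mol %), CH2Cl2 (0.01 M), −78 to −20 °C
Reagents that add atoms: none
Why: Intramolecular Friedel–Crafts alkylation closing the six-membered ring B: ionization gives the C7' benzylic cation stabilized by the para silyloxy group, which is attacked by the ring A carbon ortho to one methoxy and para to the other (C2 and C6 being equivalent); C7' is set by substrate control, the guaiacyl group going pseudoaxial to avoid the peri C3 methoxy and anti to the axial C8' methyl while the C8 methyl stays equatorial, which is the 7',8'-trans (7'R) arrangement.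

Step 10
Reactants: 16 (7'R,8R,8'R)-3,3',5-trimethoxy-4,4'-bis(triisopropylsilyloxy)-2,7'-cyclolignan
Product: 17 (−)-(7'R,8R,8'R)-4,4'-dihydroxy-3,3',5-trimethoxy-2,7'-cyclolignan
Conditions: Bu4NF, AcOH, THF, 0 °C to rt, under argon
Reagents that add atoms: none
Why: Fluoride-induced cleavage of both aryl silyl ethers (driven by Si–F bond formation), buffered with acetic acid so that the electron-rich phenols are not left as air-sensitive phenoxides; no stereocentre is involved.

**Compound list**

1 | 2,3-dimethylmaleic anhydride | CC1=C(C)C(=O)OC1=O | starting material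
2 | meso-2,3-dimethylsuccinic anhydride, (3R,4S)-3,4-dimethyloxolane-2,5-dione | C[C@@H]1C(=O)OC(=O)[C@@H]1C | intermediate
3 | 4-bromo-2,6-dimethoxyphenol | COc1cc(Br)cc(OC)c1O | starting material
4 | (4-bromo-2,6-dimethoxyphenoxy)triisopropylsilane | COc1cc(Br)cc(OC)c1O[Si](C(C)C)(C(C)C)C(C)C | intermediate
5 | [3,5-dimethoxy-4-(triisopropylsilyloxy)phenyl]lithium | [Li]c1cc(OC)c(O[Si](C(C)C)(C(C)C)C(C)C)c(OC)c1 | intermediate
6 | [3,5-dimethoxy-4-(triisopropylsilyloxy)phenyl]zinc trifluoromethanesulfonate | FC(F)(F)S(=O)(=O)O[Zn]c1cc(OC)c(O[Si](C(C)C)(C(C)C)C(C)C)c(OC)c1 | intermediate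
7 | (2R,3S)-4-[3,5-dimethoxy-4-(triisopropylsilyloxy)phenyl]-2,3-dimethyl-4-oxobutanoic acid | COc1cc(C(=O)[C@@H](C)[C@H](C(=O)O)C)cc(OC)c1O[Si](C(C)C)(C(C)C)C(C)C | intermediate
8 | (2R,3R)-4-[3,5-dimethoxy-4-(triisopropylsilyloxy)phenyl]-2,3-dimethylbutanoic acid | COc1cc(C[C@@H](C)[C@H](C(=O)O)C)cc(OC)c1O[Si](C(C)C)(C(C)C)C(C)C | intermediate
9 | (2R,3R)-4-[3,5-dimethoxy-4-(triisopropylsilyloxy)phenyl]-1-(imidazol-1-yl)-2,3-dimethylbutan-1-one | COc1cc(C[C@@H](C)[C@H](C(=O)n2ccnc2)C)cc(OC)c1O[Si](C(C)C)(C(C)C)C(C)C | intermediate
10 | (2R,3R)-4-[3,5-dimethoxy-4-(triisopropylsilyloxy)phenyl]-N-methoxy-N,2,3-trimethylbutanamide | COc1cc(C[C@@H](C)[C@H](C(=O)N(C)OC)C)cc(OC)c1O[Si](C(C)C)(C(C)C)C(C)C | intermediate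
11 | 4-bromo-2-methoxyphenol | COc1cc(Br)ccc1O | starting material
12 | (4-bromo-2-methoxyphenoxy)triisopropylsilane | COc1cc(Br)ccc1O[Si](C(C)C)(C(C)C)C(C)C | intermediate
13 | [3-methoxy-4-(triisopropylsilyloxy)phenyl]magnesium bromide | COc1cc([Mg]Br)ccc1O[Si](C(C)C)(C(C)C)C(C)C | intermediate
14 | (2R,3R)-4-[3,5-dimethoxy-4-(triisopropylsilyloxy)phenyl]-1-[3-methoxy-4-(triisopropylsilyloxy)phenyl]-2,3-dimethylbutan-1-one | COc1cc(C[C@@H](C)[C@H](C(=O)c2ccc(O[Si](C(C)C)(C(C)C)C(C)C)c(OC)c2)C)cc(OC)c1O[Si](C(C)C)(C(C)C)C(C)C | intermediate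
15 | (1RS,2R,3R)-4-[3,5-dimethoxy-4-(triisopropylsilyloxy)phenyl]-1-[3-methoxy-4-(triisopropylsilyloxy)phenyl]-2,3-dimethylbutan-1-ol | COc1cc(C[C@@H](C)[C@H](C(O)c2ccc(O[Si](C(C)C)(C(C)C)C(C)C)c(OC)c2)C)cc(OC)c1O[Si](C(C)C)(C(C)C)C(C)C | intermediate
16 | (7'R,8R,8'R)-3,3',5-trimethoxy-4,4'-bis(triisopropylsilyloxy)-2,7'-cyclolignan | COc1cc([C@@H]2c3c(cc(OC)c(O[Si](C(C)C)(C(C)C)C(C)C)c3OC)C[C@@H](C)[C@H]2C)ccc1O[Si](C(C)C)(C(C)C)C(C)C | intermediate
17 | (−)-(7'R,8R,8'R)-4,4'-dihydroxy-3,3',5-trimethoxy-2,7'-cyclolignan, (6R,7R,8R)-8-(4-hydroxy-3-methoxyphenyl)-1,3-dimethoxy-6,7-dimethyl-5,6,7,8-tetrahydronaphthalen-2-ol | COc1cc([C@@H]2c3c(cc(OC)c(O)c3OC)C[C@@H](C)[C@H]2C)ccc1O | target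

**Step count and risks**

Total step count: 10 (step 1 prepares the anhydride, steps 2 and 6 the two aryl bromides).
Longest linear sequence: 8 steps (from 1 or from 3: steps 1 or 2, then 3, 4, 5, 7, 8, 9, 10).

Steps most likely to fail:

Step 3. The catalyst may discriminate poorly between the two enantiotopic acyl–oxygen bonds, or aryl transfer from zinc to rhodium may be slow so that the arylzinc is lost by protonation. The fallback moves the desymmetrization to an alcoholysis and forms the aryl–acyl bond afterwards. It sets out from anhydride 2 and returns at keto acid 7.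
- Anhydride 2 is opened with benzyl alcohol under cinchona alkaloid mediation (quinine or quinidine, whichever directs the alcohol to the carbonyl on the (R)-configured carbon; toluene, −55 °C) to give the hemiester (2S,3R)-4-(benzyloxy)-2,3-dimethyl-4-oxobutanoic acid F1.
- The free acid is converted (EtSH, EDC, cat. DMAP, CH2Cl2, 0 °C) into the thioester benzyl (2R,3S)-4-(ethylsulfanyl)-2,3-dimethyl-4-oxobutanoate F2.
- Fukuyama coupling of F2 with arylzinc 6, made from 4 as in step 3 (cat. PdCl2(PPh3)2, THF/toluene, rt), should give the keto ester benzyl (2R,3S)-4-[3,5-dimethoxy-4-(triisopropylsilyloxy)phenyl]-2,3-dimethyl-4-oxobutanoate F3.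
- Hydrogenolysis of the benzyl ester (H2, 10% Pd/C, EtOAc, rt) then frees acid 7.

Step 4. The C3 configuration may erode in TFA, either by acid-promoted enolization of the aryl ketone or by proton loss from the benzylic cation followed by reprotonation. The reduction may also stop at the benzylic γ-lactone, because the 4-oxygen of the trioxygenated ring is twisted out of conjugation and the cation forms slowly. The fallback replaces the cationic reduction by a surface hydrogenolysis. It sets out from keto acid 7 and returns at acid 8.
- The ketone is reduced with NaBH4 (THF/MeOH, 0 °C) and the hydroxy acid is closed by mild acidification to the lactone (3R,4S,5RS)-5-[3,5-dimethoxy-4-(triisopropylsilyloxy)phenyl]-3,4-dimethyloxolan-2-one F4.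
- The benzylic C–O bond of F4 is cleaved by catalytic hydrogenolysis (H2, 10% Pd/C, AcOH, 50 °C), which the silyl ether tolerates, to give acid 8.

Step 9. Ring A may attack the C7' cation with insufficient facial selectivity, so that the 7',8'-cis isomer forms beside the trans one, or the cation may lose the C8' proton and reprotonate. The fallback closes ring B first by acylation (Haworth-type closure) and brings in the guaiacyl ring afterwards by intermolecular attack on the cyclic cation. It sets out from acid 8 and returns at target 17.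
- Intramolecular Friedel–Crafts acylation of 8 (TFAA, CH2Cl2, 0 °C to rt) gives the tetralone (2R,3R)-6,8-dimethoxy-2,3-dimethyl-7-(triisopropylsilyloxy)-3,4-dihydronaphthalen-1(2H)-one F5. It is kept cold and free of base because C8' is now enolizable.
- NaBH4 (MeOH/THF, 0 °C) gives the tetralol (1RS,2R,3R)-6,8-dimethoxy-2,3-dimethyl-7-(triisopropylsilyloxy)-1,2,3,4-tetrahydronaphthalen-1-ol F6.
- F6 is ionized with BF3·OEt2 in the presence of excess 2-methoxyphenol (CH2Cl2, −40 °C). The phenol should attack through its carbon para to the hydroxyl and anti to the adjacent C8' methyl, giving (7'R,8R,8'R)-4'-hydroxy-3,3',5-trimethoxy-4-(triisopropylsilyloxy)-2,7'-cyclolignan F7.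
- Desilylation as in step 10 (Bu4NF, AcOH, THF) gives 17.

**Further compounds**

F1 | step 3 | (2S,3R)-4-(benzyloxy)-2,3-dimethyl-4-oxobutanoic acid | OC(=O)[C@@H](C)[C@H](C(=O)OCc1ccccc1)C
F2 | step 3 | benzyl (2R,3S)-4-(ethylsulfanyl)-2,3-dimethyl-4-oxobutanoate | CCSC(=O)[C@@H](C)[C@H](C(=O)OCc1ccccc1)C
F3 | step 3 | benzyl (2R,3S)-4-[3,5-dimethoxy-4-(triisopropylsilyloxy)phenyl]-2,3-dimethyl-4-oxobutanoate | COc1cc(C(=O)[C@@H](C)[C@H](C(=O)OCc2ccccc2)C)cc(OC)c1O[Si](C(C)C)(C(C)C)C(C)C
F4 | step 4 | (3R,4S,5RS)-5-[3,5-dimethoxy-4-(triisopropylsilyloxy)phenyl]-3,4-dimethyloxolan-2-one | COc1cc(C2OC(=O)[C@H](C)[C@@H]2C)cc(OC)c1O[Si](C(C)C)(C(C)C)C(C)C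
F5 | step 9 | (2R,3R)-6,8-dimethoxy-2,3-dimethyl-7-(triisopropylsilyloxy)-3,4-dihydronaphthalen-1(2H)-one | O=C1c2c(OC)c(O[Si](C(C)C)(C(C)C)C(C)C)c(OC)cc2C[C@@H](C)[C@H]1C
F6 | step 9 | (1RS,2R,3R)-6,8-dimethoxy-2,3-dimethyl-7-(triisopropylsilyloxy)-1,2,3,4-tetrahydronaphthalen-1-ol | OC1c2c(OC)c(O[Si](C(C)C)(C(C)C)C(C)C)c(OC)cc2C[C@@H](C)[C@H]1C
F7 | step 9 | (7'R,8R,8'R)-4'-hydroxy-3,3',5-trimethoxy-4-(triisopropylsilyloxy)-2,7'-cyclolignan | COc1cc([C@@H]2c3c(cc(OC)c(O[Si](C(C)C)(C(C)C)C(C)C)c3OC)C[C@@H](C)[C@H]2C)ccc1O
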